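**Retrosynthetic overview**
- α-Tocotrienol (2R,3'E,7'E) ⇐ MOM-ether deprotection ⇐ enantioselective Markovnikov hydroalkoxylation of a phenol onto a 1,1-disubstituted alkene (Co–H HAT radical-polar crossover). This step closes the only ring formed in the route and sets C2.
- That cyclisation precursor ⇐ Wittig methylenation of a hydroxy-ketone ⇐ kinetic, methyl-side C-alkylation of the trimethylhydroquinone (TMHQ)/methyl vinyl ketone (MVK) adduct with (E,E)-farnesyl bromide. This pre-installs both E-alkenes.
- The aryl–CH2CH2–C(=O) unit ⇐ Friedel–Crafts/Michael annulation of commercial TMHQ with MVK.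

Assumptions:
- The target SMILES is (2R,3'E,7'E)-α-tocotrienol (natural configuration).
- (2E,6E)-Farnesol, TMHQ and MVK are commercial.
- The chiral Co(salen) enantiomer must be matched empirically to give 2R.
- All steps run under N2/Ar because hydroquinone and tocochromanol intermediates are air-sensitive.

---

**Step 1**
Reactants: 1 (2E,6E)-farnesol
Product: 2 (2E,6E)-farnesyl bromide
Conditions: PBr3 (0.4 equiv), Et2O, 0 °C, 1 h; use crude immediately
Reagents that add atoms: PBr3, BrP(Br)Br (Br ends up in the product)
Why: SN2 conversion of a primary allylic alcohol to the bromide with no allylic transposition, so all E-geometry is retained; no stereocentre is formed.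

**Step 2**
Reactants: 3 2,3,5-trimethylhydroquinone; 4 methyl vinyl ketone
Product: 5 2,5,7,8-tetramethylchroman-2,6-diol (racemic hemiketal; ring-chain tautomer of 4-(2,5-dihydroxy-3,4,6-trimethylphenyl)butan-2-one)
Conditions: MVK (1.2 equiv), cat. ZnCl2, cat. HCl, AcOH, 50 °C
Reagents that add atoms: none beyond reactant 4 (C=CC(C)=O)
Why: Friedel–Crafts (Michael-type) alkylation at the only free ring carbon, ortho to OH, followed by intramolecular hemiketalisation. The labile hemiketal centre is destroyed in Step 4, so its configuration is irrelevant.

**Step 3**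
Reactants: 5
Product: 6 6-(methoxymethoxy)-2,5,7,8-tetramethylchroman-2-ol (hemiketal; open form is 4-[2-hydroxy-5-(MOM-oxy)-3,4,6-trimethylphenyl]butan-2-one)
Conditions: NaH (1.05 equiv), THF/DMF, 0 °C; then MOMCl (1.1 equiv), 0 °C to rt
Reagents that add atoms: MOMCl, ClCOC
Why: Protecting-group installation. With one equivalent of base only the acidic free phenol is deprotonated, because the hemiketal O1 is tied up in the ring. The MOM ether survives LDA, ylides and HAT conditions and can be removed later without Brønsted acid.

**Step 4**
Reactants: 6; 2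
Product: 7 (6E,10E)-configured hydroxy-ketone: 1-[2-hydroxy-5-(MOM-oxy)-3,4,6-trimethylphenyl]-7,11,15-trimethylhexadeca-... i.e. ArCH2CH2C(=O)CH2CH2CH=C(Me)CH2CH2CH=C(Me)CH2CH2CH=CMe2, phenol free
Conditions: LDA (2.2 equiv), THF/DMPU, –78 °C, 30 min (first equivalent opens the hemiketal to the phenoxide-ketone, second forms the methyl-side enolate); add 2 at –78 °C, warm to 0 °C
Reagents that add atoms: none (the farnesyl unit comes from reactant 2, CC(C)=CCC/C(C)=C/CC/C(C)=C/CBr)
Why: Kinetic dianion alkylation. LDA deprotonates the less hindered CH3 of the methyl ketone, and SN2 attack at the primary allylic carbon (α-attack, no SN2′) keeps the E,E-geometry. The hindered phenoxide is a poor O-alkylation partner. No stereocentre is formed.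

**Step 5**
Reactants: 7
Product: 8 2-[3-methylene-(farnesylethyl)chain]: ArCH2CH2C(=CH2)CH2CH2CH=C(Me)CH2CH2CH=C(Me)CH2CH2CH=CMe2, phenol free, MOM-protected para-OH
Conditions: Ph3P+CH3 Br– (3 equiv), KOtBu (3 equiv), THF, 0 °C to rt
Reagents that add atoms: methyltriphenylphosphonium bromide, C[P+](c1ccccc1)(c1ccccc1)c1ccccc1.[Br-] (supplies the =CH2 carbon)
Why: Wittig methylenation of an enolisable ketone with the small, non-stabilised ylide. The excess ylide covers the acidic phenol. The product is a 1,1-disubstituted alkene, a prochiral handle for Step 6.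

**Step 6**
Reactants: 8
Product: 9 (2R)-MOM-α-tocotrienol
Conditions: Co(salen) catalyst (5 mol %, whichever enantiomer leads to the 2R product; N,N'-bis(3,5-di-tert-butylsalicylidene)-trans-1,2-cyclohexanediamine cobalt, oxidised to Co(III) in situ), N-fluoro-2,4,6-trimethylpyridinium triflate (2 equiv), PhSiH3 (1.5 equiv), PhCF3, 0 °C to rt, 12 h
Reagents that add atoms: none (only H from the silane is incorporated)
Why: Proposed new method: Co–H hydrogen-atom transfer occurs preferentially at the unhindered 1,1-disubstituted alkene, leaving the three hindered trisubstituted alkenes untouched. This gives a tertiary radical that is captured by the chiral Co complex and oxidised to an alkyl-Co(IV) (carbocation equivalent). The tethered phenol O then displaces Co(IV) intramolecularly in a 6-exo Markovnikov closure, and the chiral salen pocket controls the face of C–O bond formation, setting the quaternary C2 as R. The closest known reaction is Co(salen)/N-fluoropyridinium/silane radical-polar-crossover hydroalkoxylation of alkenols, including racemic 2,2-dialkylchroman formation from alkenyl phenols. The new elements are an electron-rich tocopherol-type phenol, a polyprenyl substrate and enantiocontrol at this centre.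

**Step 7**
Reactants: 9
Product: 10 (2R,3'E,7'E)-α-tocotrienol
Conditions: ZnBr2 (3 equiv), n-PrSH (10 equiv), CH2Cl2, 0 °C to rt, 30 min, degassed, dark
Reagents that add atoms: none (the MOM group is lost)
Why: Lewis-acid/thiol cleavage of the MOM acetal avoids strong Brønsted acid that could protonate the polyene or the chroman ether. No bond to C2 is touched, so the stereocentre is preserved.

---

**Compound list**

| No. | Name | SMILES | Role |
|---|---|---|---|
| 1 | (2E,6E)-farnesol | CC(C)=CCC/C(C)=C/CC/C(C)=C/CO | starting material |
| 2 | (2E,6E)-farnesyl bromide | CC(C)=CCC/C(C)=C/CC/C(C)=C/CBr | intermediate |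
| 3 | 2,3,5-trimethylhydroquinone | Oc1cc(C)c(O)c(C)c1C | starting material |
| 4 | methyl vinyl ketone | C=CC(C)=O | starting material |
| 5 | 2,5,7,8-tetramethylchroman-2,6-diol (racemic) | CC1(O)CCc2c(C)c(O)c(C)c(C)c2O1 | intermediate |
| 6 | 6-(methoxymethoxy)-2,5,7,8-tetramethylchroman-2-ol | CC1(O)CCc2c(C)c(OCOC)c(C)c(C)c2O1 | intermediate |
| 7 | hydroxy-ketone (open form of the alkylated hemiketal) | CC(C)=CCC/C(C)=C/CC/C(C)=C/CCC(=O)CCc1c(C)c(OCOC)c(C)c(C)c1O | intermediate |
| 8 | 1,1-disubstituted alkenyl phenol | CC(C)=CCC/C(C)=C/CC/C(C)=C/CCC(=C)CCc1c(C)c(OCOC)c(C)c(C)c1O | intermediate |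
| 9 | (2R)-MOM-α-tocotrienol | CC(C)=CCC/C(C)=C/CC/C(C)=C/CC[C@]1(C)CCc2c(C)c(OCOC)c(C)c(C)c2O1 | intermediate |
| 10 | (2R,3'E,7'E)-α-tocotrienol | CC(C)=CCC/C(C)=C/CC/C(C)=C/CC[C@]1(C)CCc2c(C)c(O)c(C)c(C)c2O1 | target |

**Totals:** 7 steps in total. The longest linear sequence is 6 steps (TMHQ → Steps 2–7). The farnesyl bromide branch is 1 step and joins at Step 4.

**Three steps most likely to fail**
1. **Step 6** (asymmetric HAT hydroalkoxylation). Possible problems are oxidation of the electron-rich phenol/arene, loss of chemoselectivity towards the trisubstituted alkenes, and modest ee. Fallback: a Pd-catalysed asymmetric intramolecular allylic etherification route. Cyclise the phenol–allylic carbonate ArCH2CH2C(Me)=CHCH2OBoc with Pd/Trost ligand (in the enantiomer that ultimately leads to (2R)-9) to give the 2-methyl-2-vinylchroman. Then hydroborate the vinyl group (9-BBN) and couple it by B-alkyl Suzuki with the (E,E)-vinyl iodide I–CH=C(Me)CH2CH2CH=C(Me)CH2CH2CH=CMe2.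
2. **Step 4** (regioselectivity of the dianion alkylation, C- versus O-alkylation). Fallback: make the full-chain vinyl ketone CH2=CH–CO–CH2CH2CH=C(Me)… from the farnesyl-malonate-derived acid via its Weinreb amide and vinylMgBr. Then run the TMHQ/enone annulation (Step 2) on that enone to give the full-chain hemiketal directly, and continue with MOM protection and Wittig methylenation.
3. **Step 2** (acid-mediated TMHQ/MVK annulation, with risks of MVK oligomerisation and hydroquinone oxidation). Fallback: use the dihydrocoumarin route. Condense TMHQ with acrylic acid to give 6-hydroxy-5,7,8-trimethylchroman-2-one, protect the phenol as the MOM ether, then add MeMgBr (1 equiv, –78 °C) to the lactone to obtain hemiketal 6.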